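**Plan**

- Retrosynthetic cuts, in order: the six phenol O–Si bonds; the bond from C5 of the benzofuran to the vinyl carbon (Mizoroki–Heck on a C5 triflate); then, in one event, O1–C2 and C3a–C3 of the dihydrofuran ring. This leads back to piceatannol 1 (as its tetrasilyl ether 2) and 1,4-benzoquinone 3.
- Forward: 1 is silylated to 2; 2 and 3 combine through zwitterion 4 to dihydrobenzofuran-5-ol 5, closing the five-membered oxygen ring while the quinone ring becomes the benzo ring; 5 gives triflate 6; aldehyde 7 is silylated (8) and methylenated to styrene 9; 6 and 9 give 10; desilylation gives 11.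
- Enabling feature: the oxygen para to the alkene on the catechol ring (the C2 aryl) makes the alkene carbon beside the resorcinol ring (future C3) nucleophilic and stabilises positive charge on the other alkene carbon (future C2); the resorcinol ring has only meta oxygens. C5 of the benzo ring lies para to O1, where the second oxygen of a quinone ends up, so 3 stands in, dearomatised, for a para-substituted phenol and leaves one free hydroxyl as the handle for the stilbene arm.
- Stereochemistry: both centres (2S,3S, trans) arise in the key step, C3 under a chiral oxazaborolidinium Lewis acid and C2 trans to it in the ring closure; no later step touches them.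

Key step: step 2

Assumption: the (S)-catalyst is taken to give the (2S,3S) series by analogy with its usual quinone-face model; if the mirror-image series forms, the (R)-catalyst is used instead. Intermediate 4 is drawn without the boron catalyst it carries on the enolate oxygen, and its ring sp3 carbon is left undefined because that centre is lost on aromatisation.

**Step 1**
Reactants: 1 piceatannol, (E)-3,3',4,5'-tetrahydroxystilbene
Product: 2 (E)-3,3',4,5'-tetrakis(tert-butyldimethylsilyloxy)stilbene
Conditions: TBSCl (5 equiv), imidazole (10 equiv), DMF, 0 °C to rt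
Reagents that add atoms: tert-butyldimethylsilyl chloride (TBSCl), CC(C)(C)[Si](C)(C)Cl
Why: Imidazole-promoted silylation of phenols caps all four hydroxyls, so that no O–H quenches the Lewis acid of step 2, the para silyloxy group keeps the catechol ring a donor, and the bulky groups shield the open positions of the resorcinol ring.

**Step 2**
Reactants: 2 (E)-3,3',4,5'-tetrakis(tert-butyldimethylsilyloxy)stilbene; 3 1,4-benzoquinone
Product: 5 (2S,3S)-2-[3,4-bis(tert-butyldimethylsilyloxy)phenyl]-3-[3,5-bis(tert-butyldimethylsilyloxy)phenyl]-2,3-dihydro-1-benzofuran-5-ol, via benzylic-cation zwitterion 4 (not isolated)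
Conditions: (S)-1-(o-tolyl)-3,3-diphenyltetrahydro-1H,3H-pyrrolo[1,2-c][1,3,2]oxazaborole (20 mol%), HNTf2 (16 mol%), CH2Cl2, −78 to −20 °C; aq. NaHCO3 quench
Reagents that add atoms: none
Why: Proposed new method: the boron atom of the chiral oxazaborolidinium ion binds one carbonyl oxygen of 3 and makes the ring carbon β to it strongly electrophilic; the alkene carbon of 2 next to the resorcinol ring adds there (C3a–C3 bond) to give zwitterion 4, whose benzylic cation, stabilised by the para silyloxy group of the catechol ring, is captured by the neighbouring unbound quinone oxygen (O1–C2 bond), and loss of the ring proton re-aromatises the carbocycle and releases the catalyst. The closest known reaction types are the oxazaborolidinium-catalysed enantioselective [3+2] cycloaddition of an alkoxybenzoquinone with a cyclic enol ether and the Lewis acid-promoted formal [3+2] cycloaddition of 1,4-benzoquinones with 1-arylpropenes; new here is the pairing of unsubstituted benzoquinone with a 1,2-diarylethene under a chiral catalyst. The only ring closed, the dihydrofuran, closes in a 5-exo-trig mode, the oxygen attacking the cationic carbon whose charge is delocalised into the exocyclic aryl group. C3 is set in the C–C bond formation, where the catalyst screens one face of the bound quinone and the electron-rich catechol ring of 2 stacks over the quinone in an endo-like arrangement so that one face of the alkene reacts; C2 is set in the ring closure, trans to C3 because the two aryl groups avoid each other, and reversible ionisation of the C2–O bond by the acid would funnel any cis isomer to the same trans compound without touching C3. The step needs regioselectivity across the alkene, secured by the para oxygen on the catechol ring against only meta oxygens on the resorcinol ring, and chemoselectivity for the alkene over the oxygenated arenes, secured by the bulky silyl ethers flanking every open position of the resorcinol ring and by the absence of any free O–H.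

**Step 3**
Reactants: 5 (2S,3S)-2-[3,4-bis(tert-butyldimethylsilyloxy)phenyl]-3-[3,5-bis(tert-butyldimethylsilyloxy)phenyl]-2,3-dihydro-1-benzofuran-5-ol
Product: 6 (2S,3S)-2-[3,4-bis(tert-butyldimethylsilyloxy)phenyl]-3-[3,5-bis(tert-butyldimethylsilyloxy)phenyl]-2,3-dihydro-1-benzofuran-5-yl trifluoromethanesulfonate
Conditions: PhNTf2 (1.2 equiv), Et3N, DMAP (cat.), CH2Cl2, 0 °C to rt
Reagents that add atoms: N-phenylbis(trifluoromethanesulfonimide) (PhNTf2), O=S(=O)(N(c1ccccc1)S(=O)(=O)C(F)(F)F)C(F)(F)F
Why: Sulfonyl transfer to the only free phenol (aryl triflate formation) under mild amine base leaves the silyl ethers and both benzylic stereocentres untouched.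

**Step 4**
Reactants: 7 3,5-dihydroxybenzaldehyde
Product: 8 3,5-bis(tert-butyldimethylsilyloxy)benzaldehyde
Conditions: TBSCl (2.5 equiv), imidazole (5 equiv), DMF, rt
Reagents that add atoms: tert-butyldimethylsilyl chloride (TBSCl), CC(C)(C)[Si](C)(C)Cl
Why: Standard imidazole-promoted silylation of both phenols, which the aldehyde tolerates.

**Step 5**
Reactants: 8 3,5-bis(tert-butyldimethylsilyloxy)benzaldehyde
Product: 9 3,5-bis(tert-butyldimethylsilyloxy)styrene
Conditions: Ph3PCH3Br (1.3 equiv), n-BuLi (1.25 equiv), THF, 0 °C; then 8, 0 °C to rt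
Reagents that add atoms: methyltriphenylphosphonium bromide, C[P+](c1ccccc1)(c1ccccc1)c1ccccc1.[Br-]
Why: Wittig methylenation with the ylide preformed from a slight deficit of base, so that no free strong base meets the aryl silyl ethers.

**Step 6**
Reactants: 6 (2S,3S)-2-[3,4-bis(tert-butyldimethylsilyloxy)phenyl]-3-[3,5-bis(tert-butyldimethylsilyloxy)phenyl]-2,3-dihydro-1-benzofuran-5-yl trifluoromethanesulfonate; 9 3,5-bis(tert-butyldimethylsilyloxy)styrene
Product: 10 (2S,3S)-2-[3,4-bis(tert-butyldimethylsilyloxy)phenyl]-3-[3,5-bis(tert-butyldimethylsilyloxy)phenyl]-5-[(E)-2-[3,5-bis(tert-butyldimethylsilyloxy)phenyl]ethenyl]-2,3-dihydro-1-benzofuran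
Conditions: Pd(OAc)2 (5 mol%), PPh3 (15 mol%), LiCl (3 equiv), Et3N (3 equiv), DMF, 90 °C
Reagents that add atoms: none
Why: Mizoroki–Heck reaction in which zerovalent palladium inserts into the C–OTf bond, chloride keeps the arylpalladium species neutral so that the aryl group goes to the terminal alkene carbon, and syn β-hydride elimination gives the (E)-stilbene; the amine base does not epimerise C2 or C3, and any silyl loss here is harmless because step 7 removes all silyl groups.

**Step 7**
Reactants: 10 (2S,3S)-2-[3,4-bis(tert-butyldimethylsilyloxy)phenyl]-3-[3,5-bis(tert-butyldimethylsilyloxy)phenyl]-5-[(E)-2-[3,5-bis(tert-butyldimethylsilyloxy)phenyl]ethenyl]-2,3-dihydro-1-benzofuran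
Product: 11 5-[(E)-2-[(2S,3S)-2-(3,4-dihydroxyphenyl)-3-(3,5-dihydroxyphenyl)-2,3-dihydro-1-benzofuran-5-yl]ethenyl]benzene-1,3-diol (target)
Conditions: TBAF (7 equiv), AcOH (7 equiv), THF, 0 °C to rt, argon; then sulfonic acid resin, CaCO3, MeOH
Reagents that add atoms: none
Why: Fluoride-mediated desilylation cleaves the six aryl O–Si bonds, while the acetic acid buffer keeps the phenols protonated so that no 4-phenoxide can open the dihydrofuran through a para-quinone methide; the stereocentres and the (E)-alkene are unaffected.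

**Compound list**

1 | piceatannol, (E)-3,3',4,5'-tetrahydroxystilbene | Oc1cc(O)cc(/C=C/c2ccc(O)c(O)c2)c1 | starting material
2 | (E)-3,3',4,5'-tetrakis(tert-butyldimethylsilyloxy)stilbene | CC(C)(C)[Si](C)(C)Oc1cc(O[Si](C)(C)C(C)(C)C)cc(/C=C/c2ccc(O[Si](C)(C)C(C)(C)C)c(O[Si](C)(C)C(C)(C)C)c2)c1 | intermediate
3 | 1,4-benzoquinone | O=C1C=CC(=O)C=C1 | starting material
4 | benzylic-cation zwitterion: 4-oxocyclohexadienolate carrying at its sp3 ring carbon the 1-[3,5-bis(silyloxy)phenyl]-2-[3,4-bis(silyloxy)phenyl]ethyl-2-ylium chain (silyl = tert-butyldimethylsilyl; boron catalyst omitted; ring sp3 carbon undefined) | [O-]C1=CC(C(=O)C=C1)[C@H](c1cc(O[Si](C)(C)C(C)(C)C)cc(O[Si](C)(C)C(C)(C)C)c1)[CH+]c1ccc(O[Si](C)(C)C(C)(C)C)c(O[Si](C)(C)C(C)(C)C)c1 | intermediate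
5 | (2S,3S)-2-[3,4-bis(tert-butyldimethylsilyloxy)phenyl]-3-[3,5-bis(tert-butyldimethylsilyloxy)phenyl]-2,3-dihydro-1-benzofuran-5-ol | Oc1ccc2c(c1)[C@H](c1cc(O[Si](C)(C)C(C)(C)C)cc(O[Si](C)(C)C(C)(C)C)c1)[C@@H](c1ccc(O[Si](C)(C)C(C)(C)C)c(O[Si](C)(C)C(C)(C)C)c1)O2 | intermediate
6 | (2S,3S)-2-[3,4-bis(tert-butyldimethylsilyloxy)phenyl]-3-[3,5-bis(tert-butyldimethylsilyloxy)phenyl]-2,3-dihydro-1-benzofuran-5-yl trifluoromethanesulfonate | O=S(=O)(Oc1ccc2c(c1)[C@H](c1cc(O[Si](C)(C)C(C)(C)C)cc(O[Si](C)(C)C(C)(C)C)c1)[C@@H](c1ccc(O[Si](C)(C)C(C)(C)C)c(O[Si](C)(C)C(C)(C)C)c1)O2)C(F)(F)F | intermediate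
7 | 3,5-dihydroxybenzaldehyde | O=Cc1cc(O)cc(O)c1 | starting material
8 | 3,5-bis(tert-butyldimethylsilyloxy)benzaldehyde | O=Cc1cc(O[Si](C)(C)C(C)(C)C)cc(O[Si](C)(C)C(C)(C)C)c1 | intermediate
9 | 3,5-bis(tert-butyldimethylsilyloxy)styrene | C=Cc1cc(O[Si](C)(C)C(C)(C)C)cc(O[Si](C)(C)C(C)(C)C)c1 | intermediate
10 | (2S,3S)-2-[3,4-bis(tert-butyldimethylsilyloxy)phenyl]-3-[3,5-bis(tert-butyldimethylsilyloxy)phenyl]-5-[(E)-2-[3,5-bis(tert-butyldimethylsilyloxy)phenyl]ethenyl]-2,3-dihydro-1-benzofuran | CC(C)(C)[Si](C)(C)Oc1cc(O[Si](C)(C)C(C)(C)C)cc(/C=C/c2ccc3c(c2)[C@H](c2cc(O[Si](C)(C)C(C)(C)C)cc(O[Si](C)(C)C(C)(C)C)c2)[C@@H](c2ccc(O[Si](C)(C)C(C)(C)C)c(O[Si](C)(C)C(C)(C)C)c2)O3)c1 | intermediate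
11 | 5-[(E)-2-[(2S,3S)-2-(3,4-dihydroxyphenyl)-3-(3,5-dihydroxyphenyl)-2,3-dihydro-1-benzofuran-5-yl]ethenyl]benzene-1,3-diol | Oc1cc(O)cc(/C=C/c2ccc3c(c2)[C@H](c2cc(O)cc(O)c2)[C@@H](c2ccc(O)c(O)c2)O3)c1 | target

**Count and risks**

Total step count: 7. Longest linear sequence: 5 (steps 1, 2, 3, 6, 7).

Steps most likely to fail:

1. Step 2 (Proposed new method). The catalyst-bound, unsubstituted quinone may discriminate poorly between the two faces of the acyclic alkene, eroding enantiomeric purity, and turnover may be slow. The fallback uses known chemistry, sets out from 2 and 3 and comes back at 5. The two compounds are combined under an achiral Lewis acid (BF3·OEt2, CH2Cl2, −78 °C), the known Lewis acid-promoted formal [3+2] cycloaddition of 1,4-benzoquinones with aryl alkenes. This should give the trans phenol as a racemate, that is 5 together with its mirror image, (2R,3R)-2-[3,4-bis(tert-butyldimethylsilyloxy)phenyl]-3-[3,5-bis(tert-butyldimethylsilyloxy)phenyl]-2,3-dihydro-1-benzofuran-5-ol F1. Preparative chromatography on a chiral polysaccharide phase removes F1 and delivers 5.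

2. Step 6. The styrene may insert with the aryl group at its internal carbon, or the triflate may be reduced if oxidative addition into the electron-rich aryl triflate lags. The fallback sets out from 9, uses 6, and comes back at 10. Cross-metathesis of 9 with vinylboronic acid pinacol ester (second-generation Hoveyda–Grubbs catalyst, CH2Cl2, 40 °C) should give (E)-2-[3,5-bis(tert-butyldimethylsilyloxy)phenyl]ethenylboronic acid pinacol ester F2, which fixes both the position and the (E)-geometry of the alkene. Suzuki–Miyaura coupling of F2 with 6 (PdCl2(dppf), K3PO4, dioxane/H2O, 80 °C) then gives 10.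

3. Step 7. The freed catechol may oxidise in air, a phenoxide may open the dihydrofuran through a para-quinone methide (epimerising C2), and the polar hexaphenol may be lost when ammonium salts are removed. The fallback sets out from 10 and comes back at 11. After desilylation as in step 7, the crude phenols are acetylated in the same flask (Ac2O, pyridine, DMAP) to the hexaacetate of the target, 5-[(E)-2-[(2S,3S)-2-(3,4-diacetoxyphenyl)-3-(3,5-diacetoxyphenyl)-2,3-dihydro-1-benzofuran-5-yl]ethenyl]-1,3-phenylene diacetate F3. F3 is stable and can be purified on silica; mild methanolysis (Et3N, degassed MeOH, rt, argon) then releases 11.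

**Further compounds**

F1 | step 2 | (2R,3R)-2-[3,4-bis(tert-butyldimethylsilyloxy)phenyl]-3-[3,5-bis(tert-butyldimethylsilyloxy)phenyl]-2,3-dihydro-1-benzofuran-5-ol | Oc1ccc2c(c1)[C@@H](c1cc(O[Si](C)(C)C(C)(C)C)cc(O[Si](C)(C)C(C)(C)C)c1)[C@H](c1ccc(O[Si](C)(C)C(C)(C)C)c(O[Si](C)(C)C(C)(C)C)c1)O2
F2 | step 6 | (E)-2-[3,5-bis(tert-butyldimethylsilyloxy)phenyl]ethenylboronic acid pinacol ester | CC(C)(C)[Si](C)(C)Oc1cc(O[Si](C)(C)C(C)(C)C)cc(/C=C/B2OC(C)(C)C(C)(C)O2)c1
F3 | step 7 | 5-[(E)-2-[(2S,3S)-2-(3,4-diacetoxyphenyl)-3-(3,5-diacetoxyphenyl)-2,3-dihydro-1-benzofuran-5-yl]ethenyl]-1,3-phenylene diacetate | CC(=O)Oc1cc(OC(C)=O)cc(/C=C/c2ccc3c(c2)[C@H](c2cc(OC(C)=O)cc(OC(C)=O)c2)[C@@H](c2ccc(OC(C)=O)c(OC(C)=O)c2)O3)c1
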